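The numbers in the tables were computed with constants of no real substance; the scatter is artificial.

Which temperature leaves the most Q in a flask of this charge after 15 min?

| flask | E | L | temperature | remark | time |
|---|---|---|---|---|---|
| ash | 14 mM | 0.18 mM | −25 °C | run made earlier |  |
| larch | 14 mM | 0.29 mM | 25 °C | run made earlier |  |
| maple | 7 mM | 0.13 mM | −25 °C | run made earlier |  |
| north-west | 14 mM | 0.13 mM | 10 °C |  | 15 min |
| north | 14 mM | 0.13 mM | 70 °C |  | 15 min |
| south | 14 mM | 0.13 mM | −20 °C |  | 15 min |
| south-east | 14 mM | 0.13 mM | 40 °C |  | 15 min |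

| run | time / min | Q / % | E / % |
|---|---|---|---|
| ash | 6.00 | 9.3 | 86.9 |
| ash | 15.0 | 15.9 | 69.1 |
| ash | 30.0 | 22.4 | 45.9 |
| ash | 50.0 | 28.3 | 24.4 |
| ash | 60.0 | 29.6 | 17.7 |
| larch | 0.500 | 7.8 | 87.3 |
| larch | 1.33 | 9.4 | 84.2 |
| larch | 3.00 | 9.1 | 83.8 |
| larch | 4.00 | 9.4 | 83.9 |
| larch | 6.00 | 9.2 | 84.0 |
| maple | 6.00 | 9.2 | 85.9 |
| maple | 15.0 | 15.9 | 68.5 |
| maple | 30.0 | 22.6 | 46.4 |
| maple | 50.0 | 27.5 | 26.9 |
| maple | 60.0 | 29.3 | 19.9 |

(standard deviation of a reading: 0.3 percentage points)

- a reading or a percentage of Q counts all its forms, free or not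

* the flask with the highest amount of Q, in percent of the E charged ("all alike" if they lie within 1.5 percentage points) (north-west / north / south / south-east / all alike)
* final Q, as a percentage of the E charged, in north-west
* final Q, as a percentage of the E charged, in north
* final Q, as a percentage of the E charged, in south
* final Q, as a percentage of the E charged, in south-east

In larch, E stands near 84.0% from 1.33 min on. The converted part of the charge over the part left, here called the stop ratio, is 0.190 there. This reckoning reads that stop as a balance between E and its products, not as a dead catalyst, so the ratio should climb on cooling. Ash at −25 °C was still losing E at the end, from 24.4% to 17.7%, so its stop ratio is at least 4.65. Together the two runs give the cooling steepness, the gas constant times the change in the logarithm of the stop ratio per change of inverse temperature (a van 't Hoff slope): at least 39.3 kJ mol⁻¹.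

Carried to north-west, this puts the stop ratio at 0.441 or above, so E should flatten at 69.4% of the charge or lower. Larch puts the share of Q among the products at 0.575, and if north-west keeps that share, it should hold 17.6% of Q or more. That is more than the 15.9% ash had at 15.0 min, and south, at −20 °C, is expected to be a similar cold run, still moving along its curve. Larch, at 25 °C, stood by 1.33 min with twice the L of north-west, and north-west, at 10 °C, gets 11.3 times that span. South-east should stop early, with a reckoned stop ratio of at most 0.0891. So north-west goes first, and the thing to watch is the level at which its E goes flat.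

The forecast chooses south, with 20% there, and gives north-west 18% (from 10% to 27%), south-east 3% and north 0.5%, on the grounds that “the catalyst dies quickly when warm”. Its central north-west figure lies near the 17.6% reckoned here, but that reckoned figure is a lower mark, and the two part on which flask comes first.

The richest flask is north-west, with 27.0% of Q against 15.3% in south, 2.55% in south-east and 0.220% in north.

    X ⇌ J (K = 1.40, k = 0.380 s⁻¹, Ea = 62.0 kJ mol⁻¹, ΔH = −47.0 kJ mol⁻¹)
    Q ⇌ G (K = 1.70, k = 0.00490 s⁻¹, Ea = 76.0 kJ mol⁻¹, ΔH = −15.0 kJ mol⁻¹)
    L + Q ⇌ Z, settled at all times (K = 66.0 L mol⁻¹, ΔH = −19.0 kJ mol⁻¹)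
    E + L ⇌ X (K = 89.0 L mol⁻¹, k = 18.0 L mol⁻¹ s⁻¹, Ea = 40.0 kJ mol⁻¹, ΔH = 9.00 kJ mol⁻¹)
    J ⇌ L + Q (K = 0.180 M, k = 0.180 s⁻¹, Ea = 60.0 kJ mol⁻¹, ΔH = −36.0 kJ mol⁻¹)
    (constants at −20 °C)

North-west holds 51.0% of E at 15.0 min and 50.4% at 150 min. Its stop ratio is therefore 0.962, above the floor of 0.441. Going round once more with this ratio in place of the one from ash lifts the steepness from 39.3 kJ mol⁻¹ to 75.8 kJ mol⁻¹. Carried to south-east, that steepness leaves 95.8% of the E, and south-east holds 95.7%.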